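The cyclobutane is closed last, between C10 (the ring CH at the γ-position of the enone) and C11 (the methyl-bearing quaternary carbon next to the senecioyloxy carbinol C1). The precursor is a cis-fused cyclohexenone–cycloheptene epoxide: C10 is the γ-carbon of a silyl dienol ether, C11 the tertiary end of a C1–C11 epoxide, and both sit 1,3 across the ring fusion. Lewis-acid opening of the epoxide at C11 and capture by C10 forms the four-membered ring, the quaternary centre, the free C1 hydroxyl with defined configuration and the bicyclo[3.1.1]heptenone in one operation. The bicycle comes from a Diels–Alder reaction, a one-carbon ring expansion and a late epoxidation.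

Key step: step 13

Remark on numbering (used throughout): seven-membered ring C1 (CH–O, later senecioate) – C2 (CH2) – C3 (CH–O, later isovalerate) – C4 (CMe2) – C5 (CH) – C6 (CH) – C11 (C–Me); six-membered ring C5 – C6 – C7 (C=O) – C8 (=CH) – C9 (=C–Me) – C10 (CH).
Assumption: 4,4-dimethylcyclohexa-2,5-dien-1-one (1) and 3-methylbut-2-enal (5) are bought as catalogue compounds.
Remark on C3: the C3 silyloxy group of 4 has the configuration opposite to the target; it is used to steer the Diels–Alder reaction and is corrected in steps 9 and 10.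

Step 1
Reactants: 1 4,4-dimethylcyclohexa-2,5-dien-1-one
Product: 3 (S)-5-hydroxy-4,4-dimethylcyclohex-2-en-1-one, via β-boryl enone 2 (not isolated)
Conditions: CuCl (5 mol %), Josiphos-type bisphosphine (6 mol %, enantiomer chosen for the S product), NaOt-Bu (10 mol %), B2pin2 (1.0 equiv), THF, −20 °C, no protic additive; then 30 % H2O2, pH 7 buffer, 0 °C
Reagents that add atoms: hydrogen peroxide OO
Why: Copper-catalysed enantioselective conjugate borylation of one of the two equivalent enone arms, followed by stereoretentive C–B oxidation, should give the β-hydroxy enone; the ligand sets the C3 centre and the O-boron enolate formed after the first addition should shield the second enone until work-up.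

Step 2
Reactants: 3 (S)-5-hydroxy-4,4-dimethylcyclohex-2-en-1-one
Product: 4 (S)-5-(tert-butyldimethylsilyloxy)-4,4-dimethylcyclohex-2-en-1-one
Conditions: TBSCl, imidazole, DMF, 0 °C → rt
Reagents that add atoms: tert-butyldimethylsilyl chloride CC(C)(C)[Si](C)(C)Cl
Why: Standard silylation of a secondary alcohol under near-neutral conditions, which should not cause β-elimination of the β-hydroxy ketone.

Step 3
Reactants: 5 3-methylbut-2-enal
Product: 6 (E)-1-(tert-butyldimethylsilyloxy)-3-methylbuta-1,3-diene
Conditions: TBSOTf, Et3N, Et2O, 0 °C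
Reagents that add atoms: tert-butyldimethylsilyl triflate CC(C)(C)[Si](C)(C)OS(=O)(=O)C(F)(F)F
Why: Soft enolisation (O-silylation, then γ-deprotonation of a methyl group) should give the silyl dienol ether, mainly as the E isomer from the s-trans enal.

Step 4
Reactants: 4 (S)-5-(tert-butyldimethylsilyloxy)-4,4-dimethylcyclohex-2-en-1-one; 6 (E)-1-(tert-butyldimethylsilyloxy)-3-methylbuta-1,3-diene
Product: 7 cis-fused Diels–Alder adduct (3,8-bis-TBS-oxy-4,4,6-trimethyl-3,4,4a,5,8,8a-hexahydronaphthalen-1(2H)-one)
Conditions: Me2AlCl (1.1 equiv), CH2Cl2, −78 → −30 °C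
Reagents that add atoms: none
Why: Lewis-acid-promoted Diels–Alder reaction in which the oxygenated diene terminus should bond to the enone α-carbon (C6) and the CH2 terminus to C5, suprafacial addition gives the cis fusion, the diene should add anti to the pseudo-equatorial C3 silyloxy group (the usual sense for 5-substituted cyclohexenones) and the endo mode places the C7 silyloxy group cis to the ketone carbon.

Step 5
Reactants: 7 cis-fused Diels–Alder adduct
Product: 9 cis-fused bicyclo[5.4.0]undecenone (C11 ketone with C1 inserted between C11 and C2), via trimethylsilyl enol ether 8 (not isolated)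
Conditions: TMSCHN2 (1.3 equiv), Sc(OTf)3 (10 mol %), CH2Cl2, −40 → 0 °C; then 1 M HCl, THF, 0 °C
Reagents that add atoms: (trimethylsilyl)diazomethane C[Si](C)(C)C=[N+]=[N-]
Why: Lewis-acid-catalysed diazoalkane homologation (Tiffeneau–Demjanov-type 1,2-shift) in which the methylene C2 should migrate in preference to the ring-fusion methine C6, and silyl migration to oxygen should prevent a second insertion.

Step 6
Reactants: 9 cis-fused bicyclo[5.4.0]undecenone
Product: 10 enol triflate (C11(OTf)=C1)
Conditions: KHMDS, THF, −78 °C; then PhNTf2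
Reagents that add atoms: N-phenylbis(trifluoromethanesulfonimide) FC(F)(F)S(=O)(=O)N(c1ccccc1)S(=O)(=O)C(F)(F)F
Why: Kinetic deprotonation should occur at the C1 methylene and not at the hindered ring-fusion methine C6, and O-triflation of the enolate fixes the C11=C1 double bond.

Step 7
Reactants: 10 enol triflate
Product: 11 bis-silyl ether diene (C11(Me)=C1 and C8=C9(Me))
Conditions: MeMgBr, Fe(acac)3 (5 mol %), THF/NMP, −30 °C
Reagents that add atoms: methylmagnesium bromide C[Mg]Br
Why: Iron-catalysed Kumada-type cross-coupling of the alkenyl triflate should install the C11 methyl group without moving the double bond.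

Step 8
Reactants: 11 bis-silyl ether diene
Product: 12 diol (C7-OH and C3-OH)
Conditions: TBAF, THF, 50 °C
Reagents that add atoms: none
Why: Fluoride cleaves both silyl ethers, and no base-sensitive group is present at this stage.

Step 9
Reactants: 12 diol
Product: 13 enedione (C7 enone and C3 ketone)
Conditions: Dess–Martin periodinane, NaHCO3, CH2Cl2, 0 °C → rt
Reagents that add atoms: none
Why: Dess–Martin oxidation should convert the allylic C7 alcohol into the enone and the C3 alcohol into the ketone under buffered, non-enolising conditions that leave C6 and the C1=C11 double bond in place.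

Step 10
Reactants: 13 enedione
Product: 14 (3R)-hydroxy enone
Conditions: LiAlH(Ot-Bu)3 (1.2 equiv), THF, −78 → −30 °C
Reagents that add atoms: none
Why: Chemoselective hydride reduction of a saturated ketone beside a β,β-disubstituted enone (the selectivity known from 17-keto versus 4-en-3-one steroids), with hydride expected on the C3 face anti to C10, so that the new hydroxyl is cis to C10.

Step 11
Reactants: 14 (3R)-hydroxy enone
Product: 15 C3 isovalerate
Conditions: isovaleryl chloride, pyridine, DMAP (cat.), CH2Cl2, 0 °C → rt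
Reagents that add atoms: 3-methylbutanoyl chloride CC(C)CC(Cl)=O
Why: DMAP-catalysed acylation of the hindered secondary alcohol installs the final C3 ester, which then also serves as the protecting group.

Step 12
Reactants: 15 C3 isovalerate
Product: 16 C1–C11 epoxide
Conditions: mCPBA, NaHCO3, CH2Cl2, 0 °C
Reagents that add atoms: 3-chloroperbenzoic acid OOC(=O)c1cccc(Cl)c1
Why: Prilezhaev epoxidation in which the electron-rich trisubstituted C1=C11 alkene should react and the enone should not, with the peracid expected on the face of the seven-membered ring opposite the C6–C7 bond, which is the face on which C1 carries its oxygen in the target.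

Step 13
Reactants: 16 C1–C11 epoxide
Product: 18 tricyclic hydroxy enone (target without the senecioyl group), via silyl dienol ether 17 (not isolated)
Conditions: TBSOTf, Et3N, CH2Cl2, −78 °C; pentane, filtration, concentration; MeAlCl2 (1.5 equiv), CH2Cl2, −78 °C; aq. NaHCO3
Reagents that add atoms: none
Why: Proposed new method: MeAlCl2 binds the epoxide oxygen, the C11–O bond ionises at the tertiary centre, the γ-carbon C10 of the silyl dienol ether attacks C11 anti to the departing oxygen, and loss of the silyl group from the silyloxyallyl cation returns the C7 enone while work-up frees the C1 hydroxyl. The closest known reaction type is the Lewis-acid-promoted, epoxide-initiated cation–olefin cyclisation terminated by a silyl enol ether, here asked to close a four-membered ring through the vinylogous position, as the terpinyl-to-pinyl closure does in pinene biosynthesis. The cyclobutane closes in a 4-exo-tet mode at the epoxide carbon, and the same bond completes the bicyclo[3.1.1]heptenone. C11 is set by inversion, C10 by the cis ring fusion, which lets the C6–C11 arm reach only one face of C10, and C1 keeps the configuration set in step 12. The step needs attack through C10 and not C8 (which would give a cyclobutanone), ionisation at C11 and not displacement at C1, and ring closure faster than hydride shift or proton loss; the nucleophilic dienol ether, its irreversible desilylation and the 1,3-diaxial-like proximity of C10 and C11 when C11 is pseudo-axial on C6 should secure this.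

Step 14
Reactants: 18 tricyclic hydroxy enone
Product: 19 CNP0335239.1 (target)
Conditions: 3-methylbut-2-enoyl chloride, pyridine, DMAP, CH2Cl2, 0 °C → rt
Reagents that add atoms: 3-methylbut-2-enoyl chloride CC(C)=CC(Cl)=O
Why: Acylation of the C1 hydroxyl with the acid chloride and a weak base, chosen to avoid deconjugation through a vinylketene, should complete the target.

Compound list
1 | 4,4-dimethylcyclohexa-2,5-dien-1-one | CC1(C)C=CC(=O)C=C1 | starting material
2 | (S)-4,4-dimethyl-5-(pinacolboryl)cyclohex-2-en-1-one | O=C1C[C@H](B2OC(C)(C)C(C)(C)O2)C(C)(C)C=C1 | intermediate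
3 | (S)-5-hydroxy-4,4-dimethylcyclohex-2-en-1-one | O=C1C[C@H](O)C(C)(C)C=C1 | intermediate
4 | (S)-5-(tert-butyldimethylsilyloxy)-4,4-dimethylcyclohex-2-en-1-one | O=C1C[C@H](O[Si](C)(C)C(C)(C)C)C(C)(C)C=C1 | intermediate
5 | 3-methylbut-2-enal | CC(C)=CC=O | starting material
6 | (E)-1-(tert-butyldimethylsilyloxy)-3-methylbuta-1,3-diene | C=C(C)/C=C/O[Si](C)(C)C(C)(C)C | intermediate
7 | cis-fused Diels–Alder adduct: 3,8-bis(TBS-oxy)-4,4,6-trimethyl-3,4,4a,5,8,8a-hexahydronaphthalen-1(2H)-one; new ring anti to the (3S)-silyloxy group; C8 silyloxy group cis to the ketone carbon | O=C1C[C@H](O[Si](C)(C)C(C)(C)C)C(C)(C)[C@H]2CC(C)=C[C@@H](O[Si](C)(C)C(C)(C)C)[C@@H]12 | intermediate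
8 | ring-expanded trimethylsilyl enol ether (C11(OTMS)=C1) | C[Si](C)(C)OC1=CC[C@H](O[Si](C)(C)C(C)(C)C)C(C)(C)[C@H]2CC(C)=C[C@@H](O[Si](C)(C)C(C)(C)C)[C@@H]12 | intermediate
9 | cis-fused bicyclo[5.4.0]undecenone: C11 ketone, C7-OTBS, C8=C9(Me), (3S)-C3-OTBS, C4 gem-dimethyl | O=C1CC[C@H](O[Si](C)(C)C(C)(C)C)C(C)(C)[C@H]2CC(C)=C[C@@H](O[Si](C)(C)C(C)(C)C)[C@@H]12 | intermediate
10 | enol triflate of 9 (C11(OTf)=C1) | O=S(=O)(OC1=CC[C@H](O[Si](C)(C)C(C)(C)C)C(C)(C)[C@H]2CC(C)=C[C@@H](O[Si](C)(C)C(C)(C)C)[C@@H]12)C(F)(F)F | intermediate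
11 | bis-TBS ether diene (C11(Me)=C1, C8=C9(Me)) | CC1=CC[C@H](O[Si](C)(C)C(C)(C)C)C(C)(C)[C@H]2CC(C)=C[C@@H](O[Si](C)(C)C(C)(C)C)[C@@H]12 | intermediate
12 | diol (C7-OH, (3S)-C3-OH) | CC1=CC[C@H](O)C(C)(C)[C@H]2CC(C)=C[C@@H](O)[C@@H]12 | intermediate
13 | enedione (C7 enone, C3 ketone, C1=C11 alkene, cis-fused) | O=C1C=C(C)C[C@H]2[C@@H]1C(C)=CCC(=O)C2(C)C | intermediate
14 | (3R)-hydroxy enone (C3-OH cis to C10) | O=C1C=C(C)C[C@H]2[C@@H]1C(C)=CC[C@@H](O)C2(C)C | intermediate
15 | C3 isovalerate of 14 | O=C1C=C(C)C[C@H]2[C@@H]1C(C)=CC[C@@H](OC(=O)CC(C)C)C2(C)C | intermediate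
16 | C1–C11 epoxide of 15 (oxygen on the ring face opposite C7) | O=C1C=C(C)C[C@H]2[C@@H]1[C@]3(C)O[C@@H]3C[C@@H](OC(=O)CC(C)C)C2(C)C | intermediate
17 | TBS dienol ether of 16 (C7(OTBS)=C8–C9(Me)=C10) | CC(C)(C)[Si](C)(C)OC1=CC(C)=C[C@H]2[C@@H]1[C@]3(C)O[C@@H]3C[C@@H](OC(=O)CC(C)C)C2(C)C | intermediate
18 | tricyclic hydroxy enone (C1-OH, C3 isovalerate, C10–C11 bond closed) | O[C@@H]1C[C@@H](OC(=O)CC(C)C)C(C)(C)[C@@H]2[C@H]3C(=O)C=C(C)[C@@H]2[C@]31C | intermediate
19 | CNP0335239.1 (C1 senecioate, C3 isovalerate) | CC(C)=CC(=O)O[C@@H]1C[C@@H](OC(=O)CC(C)C)C(C)(C)[C@@H]2[C@H]3C(=O)C=C(C)[C@@H]2[C@]31C | target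

Total step count: 14. Longest linear sequence: 13 steps (steps 1, 2 and 4–14).

Steps most likely to fail

1. Step 13 (Proposed new method). The ring closure may lose to a 1,2-hydride shift of the opened epoxide (ketone formation), to proton loss giving an allylic alcohol, or to enolisation toward C6 during silylation followed by β-opening of the epoxide; participation of the C3 ester at C1 is a further possible leak. The fallback uses known chemistry only, sets out from 14 and comes back at 18. Compound 14 is ketalised with ethylene glycol and PPTS, with migration of the double bond out of conjugation, to give the β,γ-unsaturated dioxolane F1. The homoallylic C3 hydroxyl then directs VO(acac)2/t-BuOOH to the C1=C11 alkene only, giving the epoxy alcohol F2. Et2AlTMP isomerises this epoxide to the exocyclic allylic alcohol F3, and MnO2 oxidises it to the α-methylene ketone F4. mCPBA epoxidises the remaining electron-rich C9=C10 alkene on the face opposite the seven-membered ring, giving the epoxy enone F5. Conjugate reduction with L-Selectride creates the C11 methyl group and the C1/C11 enolate regiospecifically, and this enolate opens the epoxide at C10 in a 4-exo-tet intramolecular ketone alkylation to give the tricyclic hydroxy ketone F6. An Evans–Tishchenko reduction with isovaleraldehyde and catalytic SmI2 transfers hydride from the C3 hemiacetal to C1 and leaves the anti-1,3-diol as its C3 isovalerate, the ketal monoester F7. Aqueous acid removes the dioxolane and dehydrates the β-hydroxy ketone to the enone, which is 18.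

2. Step 10. The hydride may also reduce the enone, may enter C3 from the wrong face, or the alkoxide formed may move the C1=C11 double bond into conjugation or epimerise C6. The fallback separates the two oxidations; it sets out from 12 and comes back at 14. The less hindered allylic C7 hydroxyl of 12 is silylated selectively (TBSCl, imidazole, 0 °C) to give the mono-silyl ether F8, and Dess–Martin oxidation gives the C3 ketone F9, which carries no enone. Reagent-controlled reduction with (S)-Me-CBS and catecholborane (tertiary alkyl against CH2) gives the (3R)-alcohol F10. HF·pyridine then gives the diol F11, and MnO2 oxidises only the allylic alcohol to give 14.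

3. Step 5. The ring-fusion carbon C6 may migrate in place of C2, a second carbon may be inserted, or a β-silyloxy group may be lost under Lewis acid. The fallback fixes the site of insertion by an enol ether; it sets out from 7 and comes back at 9. Kinetic enolisation of 7 toward C2 (LDA with TMSCl present, −78 °C) gives the trimethylsilyl enol ether F12, and cyclopropanation (Et2Zn, CH2I2) gives the siloxycyclopropane F13, drawn as the isomer formed on the face of the C3 silyloxy group; both new centres are lost in the next operation. FeCl3 in DMF followed by NaOAc opens the internal cyclopropane bond and eliminates HCl (Saegusa–Ito ring expansion) to give the cycloheptenone F14, and conjugate reduction with Stryker's reagent gives 9.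

Further compounds
F1 | step 13 | β,γ-unsaturated dioxolane of 14 (C7 ketal, C9=C10, C1=C11, C3-OH) | CC1=CC[C@@H](O)C(C)(C)[C@H]2C=C(C)CC3(OCCO3)[C@@H]12
F2 | step 13 | C1–C11 epoxy alcohol (epoxide syn to C3-OH) | O1CCOC12CC(C)=C[C@H]3[C@@H]2[C@@]4(C)O[C@H]4C[C@@H](O)C3(C)C
F3 | step 13 | exocyclic allylic alcohol (C11=CH2, C1-OH) | O1CCOC12CC(C)=C[C@H]3[C@@H]2C(=C)[C@@H](O)C[C@@H](O)C3(C)C
F4 | step 13 | α-methylene ketone (C1=O, C11=CH2) | O1CCOC12CC(C)=C[C@H]3[C@@H]2C(=C)C(=O)C[C@@H](O)C3(C)C
F5 | step 13 | C9–C10 epoxide of F4 (oxygen anti to C11) | O1CCOC12C[C@@]4(C)O[C@H]4[C@H]3[C@@H]2C(=C)C(=O)C[C@@H](O)C3(C)C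
F6 | step 13 | tricyclic hydroxy ketone (C1 ketone, C9 tertiary alcohol, C7 ketal, C3-OH) | O=C1C[C@@H](O)C(C)(C)[C@@H]2[C@H]3C4(OCCO4)C[C@@](C)(O)[C@@H]2[C@]31C
F7 | step 13 | ketal monoester (C3 isovalerate, C1-OH anti, C9-OH) | O[C@@H]1C[C@@H](OC(=O)CC(C)C)C(C)(C)[C@@H]2[C@H]3C4(OCCO4)C[C@@](C)(O)[C@@H]2[C@]31C
F8 | step 10 | mono-silyl ether of 12 (C7-OTBS, (3S)-C3-OH) | CC1=CC[C@H](O)C(C)(C)[C@H]2CC(C)=C[C@@H](O[Si](C)(C)C(C)(C)C)[C@@H]12
F9 | step 10 | C3 ketone with C7-OTBS | CC1=CCC(=O)C(C)(C)[C@H]2CC(C)=C[C@@H](O[Si](C)(C)C(C)(C)C)[C@@H]12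
F10 | step 10 | (3R)-alcohol with C7-OTBS | CC1=CC[C@@H](O)C(C)(C)[C@H]2CC(C)=C[C@@H](O[Si](C)(C)C(C)(C)C)[C@@H]12
F11 | step 10 | diol with (3R)-C3-OH and C7-OH | CC1=CC[C@@H](O)C(C)(C)[C@H]2CC(C)=C[C@@H](O)[C@@H]12
F12 | step 5 | trimethylsilyl enol ether of 7 (C11(OTMS)=C2) | C[Si](C)(C)OC1=C[C@H](O[Si](C)(C)C(C)(C)C)C(C)(C)[C@H]2CC(C)=C[C@@H](O[Si](C)(C)C(C)(C)C)[C@@H]12
F13 | step 5 | siloxycyclopropane (CH2 bridging C11 and C2) | C[Si](C)(C)O[C@@]12C[C@@H]1[C@H](O[Si](C)(C)C(C)(C)C)C(C)(C)[C@H]3CC(C)=C[C@@H](O[Si](C)(C)C(C)(C)C)[C@@H]23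
F14 | step 5 | cycloheptenone (C11 ketone, C1=C2) | O=C1C=C[C@H](O[Si](C)(C)C(C)(C)C)C(C)(C)[C@H]2CC(C)=C[C@@H](O[Si](C)(C)C(C)(C)C)[C@@H]12
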